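| flask | starting material | protic impurity | remark | time |
|---|---|---|---|---|
| Tuesday's | 0.26 M | 5.2 mM | run made earlier |  |
| Saturday's | 0.26 M | 2.6 mM | run made earlier |  |
| Monday's | 0.26 M | 3.9 mM | run made earlier |  |
| noon | 0.26 M | 5.20 mM | everything together in a closed stirred flask, run for 40 min | 40 min |
| midnight | 0.26 M | 5.20 mM | one stirred flow tank at steady state, fed with the mixture as stated, mean residence time 40 min |  |
| spring | 0.26 M (fed, over 32.0 min) | 5.20 mM | a stirred flask in which starting material is dosed at a steady rate over 32.0 min without added volume, worked up at 40 min | 40 min |

- Tuesday's (time / min: ring / %): 5.00: 36.8; 10.0: 53.9; 15.0: 59.6; 20.0: 60.2; 25.0: 63.3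
- Saturday's (time / min: ring / %): 3.00: 27.2; 8.00: 48.6; 15.0: 59.7; 25.0: 63.8; 30.0: 65.0
- Monday's (time / min: ring / %): 3.00: 25.8; 8.00: 47.8; 15.0: 58.1; 25.0: 63.7; 30.0: 64.4

(standard deviation of a reading: 1 percentage point)

- the stated concentrations are those of everything mixed, before any reaction; amounts are the same in each set-up
- the feed brings no volume worth counting
- the earlier runs were made in a closed, stirred flask

1. the set-up with the highest amount of ring at the outlet or at the end, in percent of the starting material put in ("none" if the first two lie within 2 percentage points) (noon / midnight / spring / none)
2. amount of ring at the outlet or at the end, in percent of the starting material put in, noon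
3. amount of ring at the outlet or at the end, in percent of the starting material put in, midnight
4. amount of ring at the outlet or at the end, in percent of the starting material put in, spring

The closed flask is the easy case. Saturday's ring reaches 65.0 % at 30.0 min and Monday's 64.4 %, a gap of 0.6 percentage points against a scatter of 1 point, with protic impurity at 2.6 mM and 3.9 mM, so noon, at 40 min, belongs on that plateau. Saturday's first reading against this plateau gives 0.181 min⁻¹, the clearance constant: the pseudo-first-order rate at which starting material disappears by any path.

In spring, clearance balances the steady feed when starting material stands at 17.3 % of the charge, and the remaining 8.00 min leaves 4.07 %. The midnight tank, by the same balance, holds 12.2 %.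

Two extreme flasks follow. If the loss is first-order in starting material, the split ignores concentration, so ring is the plateau's share of what has cleared: 57.1 % in midnight and 62.4 % in spring. If the loss dies away on dilution, whatever has cleared is ring: 87.8 % in midnight and 95.9 % in spring, a ceiling higher than midnight's. The readings cannot choose between these, so this reckoning places midnight between 57.1 % and 87.8 %, and spring between 62.4 % and 95.9 %.

The forecast, holding that “The loss must therefore come from the starting material itself”, names spring, with noon 65 %, midnight 73 % and spring 77 %.

    starting material + protic impurity → quenched substrate (k = 0.101 M⁻¹ s⁻¹)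
    2 starting material → open dimer (k = 0.00360 M⁻¹ s⁻¹)
    starting material → ring (k = 0.00204 s⁻¹)
    starting material + ring → side product (k = 7.83 × 10⁻⁴ M⁻¹ s⁻¹)

The flasks give noon 65.5 %, midnight 65.5 % and spring 73.6 %, so spring leads. Midnight's outlet holds 14.3 % of starting material, and spring holds 20.5 % at 32.0 min, each more than the clearance constant of 0.181 min⁻¹ gave (12.2 % and 17.3 %). Midnight's ring stands below the forecast, with side product at 9.16 % against noon's 4.47 %. Noon, with 0.30 % of starting material left at 40 min, moves to 65.7 % by 400 min. Spring has not come to rest: 6.5 % of starting material remains at 40 min, and by 400 min its ring reaches 79.0 %.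

(The runs stem from a simulated flask with made-up constants, and the scatter is random.)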